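**Plan**

- Retrosynthesis (pterocarpan numbering): cut O11–C11a back to a cis-isoflavan-4-ol, return C6a/C11a to an isoflavone, cut the C6a–aryl bond (Suzuki–Miyaura), and open the pyranone to an ortho-hydroxyacetophenone of ring A.
- The dihydropyran ring is then cut at two bonds at once, aryl C1–O and benzylic CH2–CH2, which leads to a benzylic chloride and 2,2-dimethyloxirane.
- Enabling feature: in ring A, the carbon C1 that carries the dihydropyran oxygen lies between C2 (bearing that ring's benzylic CH2) and C11b (bearing C11a). A fluorine on C1, flanked by a benzylic carbanion and the masked acetyl group, gives a C–C–C unit that matches the C–C–O unit of the epoxide.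
- Forward order: ring A is dressed (acetyl, fluorine, CH2Cl), the dihydropyran ring is closed in the key step, then the pyranone ring (3-iodochromone), the biaryl bond, and last the pyran and furan rings of the pterocarpan.
- Stereochemistry: C6a and C11a are both set in one asymmetric transfer hydrogenation with dynamic kinetic resolution using RuCl[(S,S)-TsDPEN](p-cymene); the acid ring closure at C11a follows C6a because only the cis-fused skeleton can form.

Key step: step 7

Remark: pterocarpan numbering is used for the target; the (S,S)-catalyst is assigned on the premise that, as with chroman-4-ones, it gives the (4S)-alcohol, which corresponds to (6aS,11aS).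

**Route**

Step 1
Reactants: 1 5-fluororesorcinol (5-fluorobenzene-1,3-diol)
Product: 2 1-(2-fluoro-4,6-dihydroxyphenyl)ethan-1-one
Conditions: AcOH, BF3·OEt2, 85 °C
Reagents that add atoms: acetic acid, CC(=O)O
Why: Nencki-type Friedel–Crafts C-acylation of the resorcinol should go para to one hydroxyl and ortho to the other (the site between the two hydroxyls is the minor one), which places the acetyl carbon, the future C11a, next to the fluorine-bearing carbon.

Step 2
Reactants: 2 1-(2-fluoro-4,6-dihydroxyphenyl)ethan-1-one
Product: 3 1-[2-fluoro-6-hydroxy-4-(methoxymethoxy)phenyl]ethan-1-one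
Conditions: MOMCl (1.05 equiv), i-Pr2NEt, CH2Cl2, 0 °C
Reagents that add atoms: chloromethyl methyl ether, COCCl
Why: Williamson-type O-alkylation should take only the free para hydroxyl, because the ortho hydroxyl is tied up in a hydrogen bond to the ketone; the MOM ether is the later ortho-directing group and the final phenol protection.

Step 3
Reactants: 3 1-[2-fluoro-6-hydroxy-4-(methoxymethoxy)phenyl]ethan-1-one
Product: 4 1-[2-(benzyloxy)-6-fluoro-4-(methoxymethoxy)phenyl]ethan-1-one
Conditions: BnBr, K2CO3, DMF, 60 °C
Reagents that add atoms: benzyl bromide, BrCc1ccccc1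
Why: Williamson etherification under more forcing conditions caps the chelated phenol as a benzyl ether that withstands organolithium, Grignard and alkoxide reagents and comes off later by hydrogenolysis.

Step 4
Reactants: 4 1-[2-(benzyloxy)-6-fluoro-4-(methoxymethoxy)phenyl]ethan-1-one
Product: 5 TIPS enol ether ({1-[2-(benzyloxy)-6-fluoro-4-(methoxymethoxy)phenyl]ethenyl}oxy)triisopropylsilane
Conditions: TIPSOTf, Et3N, CH2Cl2, 0 °C → rt
Reagents that add atoms: triisopropylsilyl trifluoromethanesulfonate, CC(C)[Si](C(C)C)(C(C)C)OS(=O)(=O)C(F)(F)F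
Why: Soft enolisation with the silyl triflate and amine turns the methyl ketone into its TIPS enol ether, a helper group that hides the electrophilic carbonyl from the carbanions of steps 5 and 7.

Step 5
Reactants: 5 TIPS enol ether of 4
Product: 8 benzylic alcohol [4-(benzyloxy)-2-fluoro-6-(methoxymethoxy)-3-{1-[(triisopropylsilyl)oxy]ethenyl}phenyl]methanol, via aryllithium 6 (not isolated), via aldehyde 7 (not isolated)
Conditions: LiTMP (1.2 equiv), THF, −78 °C; DMF, −78 °C; then NaBH4, MeOH, 0 °C
Reagents that add atoms: N,N-dimethylformamide, CN(C)C=O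
Why: Directed ortho-metalation: the amide base removes the most acidic ring proton, the one flanked by fluorine and the OMOM group (the other free position lies between two ethers and is less acidic), the aryllithium is formylated by DMF (Bouveault-type) and the aldehyde is reduced in the same flask by borohydride.

Step 6
Reactants: 8 benzylic alcohol
Product: 10 benzylic chloride ({1-[6-(benzyloxy)-3-(chloromethyl)-2-fluoro-4-(methoxymethoxy)phenyl]ethenyl}oxy)triisopropylsilane, via mesylate 9 (not isolated)
Conditions: MsCl, i-Pr2NEt, CH2Cl2, 0 °C → rt; used at once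
Reagents that add atoms: methanesulfonyl chloride, CS(=O)(=O)Cl
Why: Sulfonylation of the electron-rich benzylic alcohol followed by spontaneous displacement of the mesylate by the chloride ion released from MsCl gives the benzylic chloride without acid, so that the MOM and silyl enol ethers survive.

Step 7
Reactants: 10 benzylic chloride; 11 2,2-dimethyloxirane
Product: 15 1-[7-(benzyloxy)-5-(methoxymethoxy)-2,2-dimethylchroman-8-yl]ethan-1-one, via benzylic Grignard reagent 12 (not isolated), via tertiary magnesium alkoxide 13 (not isolated), via chroman silyl enol ether 14 (not isolated)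
Conditions: Mg turnings, 2-MeTHF, 0 °C; CuI (10 mol %), 11, −30 → 0 °C; KOtBu (3 equiv), DMPU, 80 °C; then Bu4NF, rt
Reagents that add atoms: none
Why: Magnesium insertion gives the benzylic Grignard reagent 12, whose CuI-catalysed SN2 attack on the unsubstituted carbon of 2,2-dimethyloxirane makes the ArCH2–CH2 bond and leaves the tertiary alkoxide 13 tethered to the ring; after exchange to the potassium alkoxide this adds to the fluorine-bearing carbon and expels fluoride, making the aryl C–O bond (net [3+3] annulation). The closest known reaction types are the copper-catalysed opening of isobutylene oxide by benzylmagnesium halides and the intramolecular SNAr of potassium alkoxides on non-activated 3-(2-fluoroaryl)propanols to give chromans. The dihydropyran ring closes in 6-exo-trig mode, the alkoxide adding to the C–F sp2 carbon through a Meisenheimer-type adduct before fluoride leaves. No stereocentre is formed. Two selectivities are needed: the epoxide must open only at CH2, which copper catalysis at low temperature secures by suppressing Lewis-acid isomerisation and attack at the quaternary carbon, and the ring oxygen must end up on C1, which is secured because fluorine is the only leaving group on the arene and sits between the benzylic carbon and the masked acetyl carbon, while both positions ortho to the benzylic carbon are substituted so that ortho attack of the benzyl Grignard reagent is closed. The ketone travels as its TIPS enol ether so that no carbonyl meets the Grignard reagent, and Bu4NF at the end returns the ketone whether or not tert-butoxide has already cleaved the silyl group.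

Step 8
Reactants: 15 1-[7-(benzyloxy)-5-(methoxymethoxy)-2,2-dimethylchroman-8-yl]ethan-1-one
Product: 16 1-[7-hydroxy-5-(methoxymethoxy)-2,2-dimethylchroman-8-yl]ethan-1-one
Conditions: H2 (1 atm), Pd/C (10 wt % Pd on carbon), EtOAc, rt
Reagents that add atoms: none
Why: Hydrogenolysis over palladium cleaves only the benzyl ether, freeing the phenol ortho to the acetyl group while the MOM ether, the dihydropyran ring and the hindered aryl ketone are untouched.

Step 9
Reactants: 16 1-[7-hydroxy-5-(methoxymethoxy)-2,2-dimethylchroman-8-yl]ethan-1-one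
Product: 18 3-iodochromone (3-iodo-7-(methoxymethoxy)chromen-4-one with a 2,2-dimethyl-3,4-dihydro-2H-pyran ring fused across C5–C6 and its oxygen on C5), via enaminone 17 (not isolated)
Conditions: Me2NCH(OMe)2, toluene, 95 °C; then I2, pyridine, CHCl3, rt
Reagents that add atoms: N,N-dimethylformamide dimethyl acetal, COC(OC)N(C)C; iodine, II
Why: Condensation of the methyl ketone with the amide acetal gives the enaminone, and iodine triggers cyclisation of the ortho phenol onto the enamine carbon with loss of dimethylamine and iodination at C3 (3-iodochromone synthesis from enaminones), closing the pyranone ring.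

Step 10
Reactants: 19 2-bromo-5-methoxyphenol
Product: 20 5-methoxy-2-(4,4,5,5-tetramethyl-1,3,2-dioxaborolan-2-yl)phenol
Conditions: B2pin2, PdCl2(dppf) (3 mol %), KOAc, 1,4-dioxane, 90 °C
Reagents that add atoms: bis(pinacolato)diboron, CC1(C)OB(OC1(C)C)B1OC(C)(C)C(C)(C)O1
Why: Miyaura borylation of the aryl bromide, which tolerates the free phenol, gives the pinacol boronate of ring D.

Step 11
Reactants: 18 3-iodochromone; 20 5-methoxy-2-(4,4,5,5-tetramethyl-1,3,2-dioxaborolan-2-yl)phenol
Product: 21 isoflavone (3-(2-hydroxy-4-methoxyphenyl)-7-(methoxymethoxy)chromen-4-one with the same C5–C6-fused 2,2-dimethyldihydropyran ring)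
Conditions: PdCl2(dppf) (5 mol %), K2CO3, 1,4-dioxane/H2O, 80 °C
Reagents that add atoms: none
Why: Suzuki–Miyaura coupling of the 3-iodochromone with the ortho-hydroxyaryl boronate forms the C3–aryl bond of the isoflavone, the free 2′-hydroxyl being the later furan oxygen.

Step 12
Reactants: 21 isoflavone
Product: 24 (6aS,11aS)-3-O-MOM pterocarpan, via isoflavanone 22 (not isolated), via cis-isoflavan-4-ol 23 (not isolated)
Conditions: RuCl[(S,S)-TsDPEN](p-cymene) (5 mol %), HCO2H/Et3N (5:2), EtOAc, 40 °C; then HCl, EtOH, rt
Reagents that add atoms: none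
Why: Noyori–Ikariya asymmetric transfer hydrogenation: conjugate reduction gives the isoflavanone 22, whose C3 stereocentre equilibrates through the enol, and the (S,S)-catalyst reduces one enantiomer from one carbonyl face (dynamic kinetic resolution) to the cis-(3S,4S)-alcohol 23, thereby setting both stereocentres; acid then ionises the oxygen-stabilised benzylic alcohol and the 2′-hydroxyl closes the furan ring on the face of the aryl group, so that C11a follows C6a and the cis-fused (6aS,11aS) skeleton results.

Step 13
Reactants: 24 (6aS,11aS)-3-O-MOM pterocarpan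
Product: 25 target pterocarpan CNP0207547.1
Conditions: HCl (0.5 M), MeOH/THF, rt → 40 °C
Reagents that add atoms: none
Why: Acid-catalysed acetal exchange with methanol removes the MOM group under conditions mild enough to leave the benzylic ether at C11a and both stereocentres in place.

**Compound list**

1 | 5-fluororesorcinol | Oc1cc(O)cc(F)c1 | starting material
2 | 1-(2-fluoro-4,6-dihydroxyphenyl)ethan-1-one | CC(=O)c1c(F)cc(O)cc1O | intermediate
3 | 1-[2-fluoro-6-hydroxy-4-(methoxymethoxy)phenyl]ethan-1-one | CC(=O)c1c(F)cc(OCOC)cc1O | intermediate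
4 | 1-[2-(benzyloxy)-6-fluoro-4-(methoxymethoxy)phenyl]ethan-1-one | CC(=O)c1c(F)cc(OCOC)cc1OCc1ccccc1 | intermediate
5 | TIPS enol ether of 4 | C=C(O[Si](C(C)C)(C(C)C)C(C)C)c1c(F)cc(OCOC)cc1OCc1ccccc1 | intermediate
6 | aryllithium (lithium on the ring carbon between C–F and C–OMOM of 5) | [Li]c1c(F)c(C(=C)O[Si](C(C)C)(C(C)C)C(C)C)c(OCc2ccccc2)cc1OCOC | intermediate
7 | 4-(benzyloxy)-2-fluoro-6-(methoxymethoxy)-3-{1-[(triisopropylsilyl)oxy]ethenyl}benzaldehyde | O=Cc1c(F)c(C(=C)O[Si](C(C)C)(C(C)C)C(C)C)c(OCc2ccccc2)cc1OCOC | intermediate
8 | [4-(benzyloxy)-2-fluoro-6-(methoxymethoxy)-3-{1-[(triisopropylsilyl)oxy]ethenyl}phenyl]methanol | OCc1c(F)c(C(=C)O[Si](C(C)C)(C(C)C)C(C)C)c(OCc2ccccc2)cc1OCOC | intermediate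
9 | methanesulfonate of 8 | CS(=O)(=O)OCc1c(F)c(C(=C)O[Si](C(C)C)(C(C)C)C(C)C)c(OCc2ccccc2)cc1OCOC | intermediate
10 | benzylic chloride ({1-[6-(benzyloxy)-3-(chloromethyl)-2-fluoro-4-(methoxymethoxy)phenyl]ethenyl}oxy)triisopropylsilane | ClCc1c(F)c(C(=C)O[Si](C(C)C)(C(C)C)C(C)C)c(OCc2ccccc2)cc1OCOC | intermediate
11 | 2,2-dimethyloxirane (isobutylene oxide) | CC1(C)CO1 | starting material
12 | benzylic Grignard reagent from 10 | Cl[Mg]Cc1c(F)c(C(=C)O[Si](C(C)C)(C(C)C)C(C)C)c(OCc2ccccc2)cc1OCOC | intermediate
13 | chloromagnesium alkoxide of the 2-methyl-4-arylbutan-2-ol | CC(C)(CCc1c(F)c(C(=C)O[Si](C(C)C)(C(C)C)C(C)C)c(OCc2ccccc2)cc1OCOC)O[Mg]Cl | intermediate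
14 | TIPS enol ether of 15 (ring-closed chroman) | C=C(O[Si](C(C)C)(C(C)C)C(C)C)c1c(OCc2ccccc2)cc(OCOC)c2c1OC(C)(C)CC2 | intermediate
15 | 1-[7-(benzyloxy)-5-(methoxymethoxy)-2,2-dimethylchroman-8-yl]ethan-1-one | CC(=O)c1c(OCc2ccccc2)cc(OCOC)c2c1OC(C)(C)CC2 | intermediate
16 | 1-[7-hydroxy-5-(methoxymethoxy)-2,2-dimethylchroman-8-yl]ethan-1-one | CC(=O)c1c(O)cc(OCOC)c2c1OC(C)(C)CC2 | intermediate
17 | (E)-3-(dimethylamino)-1-[7-hydroxy-5-(methoxymethoxy)-2,2-dimethylchroman-8-yl]prop-2-en-1-one | CN(C)/C=C/C(=O)c1c(O)cc(OCOC)c2c1OC(C)(C)CC2 | intermediate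
18 | 3-iodo-7-(methoxymethoxy)chromen-4-one with a 2,2-dimethyldihydropyran ring fused across C5–C6 (oxygen on C5) | O=c1c(I)coc2cc(OCOC)c3c(c12)OC(C)(C)CC3 | intermediate
19 | 2-bromo-5-methoxyphenol | COc1ccc(Br)c(O)c1 | starting material
20 | 5-methoxy-2-(4,4,5,5-tetramethyl-1,3,2-dioxaborolan-2-yl)phenol | COc1ccc(B2OC(C)(C)C(C)(C)O2)c(O)c1 | intermediate
21 | isoflavone: 3-(2-hydroxy-4-methoxyphenyl) analogue of 18 | COc1ccc(-c2coc3cc(OCOC)c4c(c3c2=O)OC(C)(C)CC4)c(O)c1 | intermediate
22 | isoflavanone (2,3-dihydro-21, C3 configurationally labile) | COc1ccc(C2COc3cc(OCOC)c4c(c3C2=O)OC(C)(C)CC4)c(O)c1 | intermediate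
23 | cis-(3S,4S)-isoflavan-4-ol | COc1ccc([C@H]2COc3cc(OCOC)c4c(c3[C@H]2O)OC(C)(C)CC4)c(O)c1 | intermediate
24 | (6aS,11aS)-3-O-(methoxymethyl) ether of the target | COc1ccc2c(c1)O[C@@H]1c3c(cc(OCOC)c4c3OC(C)(C)CC4)OC[C@H]21 | intermediate
25 | target: (6aS,11aS)-3-hydroxy-9-methoxypterocarpan with a 2,2-dimethyldihydropyran ring fused at C1–C2 (oxygen on C1) | COc1ccc2c(c1)O[C@@H]1c3c(cc(O)c4c3OC(C)(C)CC4)OC[C@H]21 | target

**Step count and risks**

Total steps: 13. Longest linear sequence: 12 (steps 1–9 and 11–13; step 10 is a one-step side branch).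

Step 7 (key step). What may go wrong: Wurtz-type homocoupling of the electron-rich benzylic halide during magnesium insertion and, above all, stalling of the fluoride displacement, because the arene carries no acceptor while the ketone is masked. Fallback, from 10 back to 15: only the Grignard formation and copper-catalysed epoxide opening are run, and aqueous quench gives the tertiary alcohol F1. Bu4NF then unmasks the ketone to give the fluoro ketone F2. Ring closure is carried out as a carbonyl-activated SNAr (K2CO3 or Cs2CO3, DMF, 80 °C), in which the ortho acetyl group stabilises the Meisenheimer adduct; this should give 15.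

Step 5. What may go wrong: poor site selectivity of the deprotonation (competition from the ring position between the two ether oxygens) or loss of lithium fluoride from the ortho-fluoroaryllithium on warming (aryne formation). Fallback, from 3 back to 8: electrophilic bromination of phenol 3 with NBS should go para to the free hydroxyl, that is at the carbon between C–F and C–OMOM, to give the bromophenol F3. Benzylation as in step 3 gives the benzyl ether F4, and silylation as in step 4 gives the bromo silyl enol ether F5. Bromine–lithium exchange with n-BuLi at −78 °C then gives aryllithium 6 regiospecifically, and DMF and NaBH4 as in step 5 return to 8.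

Step 12. What may go wrong: incomplete carbonyl reduction or eroded facial selectivity because the ether oxygen at C5 of the isoflavone crowds the ketone, or elimination to the isoflav-3-ene before ring closure. Fallback, from 21 back to 24: NaBH4 reduction gives the isoflavan-4-ols F6 as a stereoisomer mixture. Acid ring closure (HCl, EtOH) converges on the racemic cis-pterocarpan, that is 24 together with its enantiomer F7. The two are separated by preparative HPLC on a chiral stationary phase to give 24.

**Further compounds**

F1 | step 7 | 4-[4-(benzyloxy)-2-fluoro-6-(methoxymethoxy)-3-{1-[(triisopropylsilyl)oxy]ethenyl}phenyl]-2-methylbutan-2-ol | CC(C)(O)CCc1c(F)c(C(=C)O[Si](C(C)C)(C(C)C)C(C)C)c(OCc2ccccc2)cc1OCOC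
F2 | step 7 | 1-[6-(benzyloxy)-2-fluoro-3-(3-hydroxy-3-methylbutyl)-4-(methoxymethoxy)phenyl]ethan-1-one | CC(=O)c1c(F)c(CCC(C)(C)O)c(OCOC)cc1OCc1ccccc1
F3 | step 5 | 1-[3-bromo-2-fluoro-6-hydroxy-4-(methoxymethoxy)phenyl]ethan-1-one | CC(=O)c1c(F)c(Br)c(OCOC)cc1O
F4 | step 5 | 1-[6-(benzyloxy)-3-bromo-2-fluoro-4-(methoxymethoxy)phenyl]ethan-1-one | CC(=O)c1c(F)c(Br)c(OCOC)cc1OCc1ccccc1
F5 | step 5 | TIPS enol ether of F4 | C=C(O[Si](C(C)C)(C(C)C)C(C)C)c1c(F)c(Br)c(OCOC)cc1OCc1ccccc1
F6 | step 12 | isoflavan-4-ol from 21 as a mixture of stereoisomers | COc1ccc(C2COc3cc(OCOC)c4c(c3C2O)OC(C)(C)CC4)c(O)c1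
F7 | step 12 | (6aR,11aR)-enantiomer of 24 | COc1ccc2c(c1)O[C@H]1c3c(cc(OCOC)c4c3OC(C)(C)CC4)OC[C@@H]21
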